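**Plan**
- Feature and last cuts: in the dihydropyranone ring (O1–C2–C3–C4–C4a–C8a), C2 and C3 each bear one methyl group and lie β and α to the C4 ketone. C2–CH3 and C3–CH3 are therefore cut together, back to the C2=C3 bond of a 2,3-unsubstituted chromone.
- Earlier cuts: O1–C2 and C2–C3 of the chromone (one carbon from a formamide acetal), C6–prenyl, C4a–acetyl, and the bond from C8 to the hexanoate chain, which goes back to a Pechmann coumarin of phloroglucinol.
- Forward: a lactone ring is fused onto the bought benzene ring (coumarin), reduced, then opened by methanol to release the side chain. Acetyl and prenyl groups follow, then the pyranone ring closes, the two methyl groups are added, and deprotection ends the route.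
- Regiochemistry: the two free ring positions become equivalent once the lactone is open. The phenol that becomes O1 is singled out by capping the other two as MOM ethers.
- Stereochemistry: the side-chain centre (S) comes from a ligand-controlled copper hydride reduction of the coumarin. C2 (S) comes from a chiral copper catalyst, and C3 (S) from C2 by anti alkylation to the trans, thermodynamically preferred ketone.

Key step: step 9

Assumption: (R)-DTBM-SEGPHOS in step 3 is taken to be the antipode that leads to 4S; the ligand is sold in both mirror-image forms, so the other antipode is used if a first run shows the opposite sense. The ferrocenyl diphosphine in step 9 is also sold in both forms, and its enantiomer is chosen so that the 2S product is formed, as checked in a first run.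

Step 1
Reactants: 1 phloroglucinol; 2 ethyl 3-oxohexanoate
Product: 3 5,7-dihydroxy-4-propyl-2H-chromen-2-one
Conditions: conc. H2SO4, 0 °C to 90 °C
Reagents that add atoms: none
Why: Pechmann condensation: the protonated β-keto ester attacks the strongly activated, threefold symmetric ring, and lactonisation with loss of water can give only one coumarin.

Step 2
Reactants: 3 5,7-dihydroxy-4-propyl-2H-chromen-2-one
Product: 4 5,7-bis(tert-butyldimethylsilyloxy)-4-propyl-2H-chromen-2-one
Conditions: TBSCl, imidazole, DMF, 40 °C
Reagents that add atoms: tert-butyldimethylsilyl chloride, CC(C)(C)[Si](C)(C)Cl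
Why: Routine imidazole-promoted silylation of phenols removes the acidic protons that would consume the copper hydride and the borane, and it makes the coumarin soluble in toluene.

Step 3
Reactants: 4 5,7-bis(tert-butyldimethylsilyloxy)-4-propyl-2H-chromen-2-one
Product: 6 (4S)-5,7-bis(tert-butyldimethylsilyloxy)-4-propylchroman-2-one, via boron ketene acetal 5 (not isolated)
Conditions: CuCl (5 mol %), NaOt-Bu (5 mol %), (R)-DTBM-SEGPHOS (5.5 mol %), pinacolborane (1.5 equiv), toluene, rt; NH4Cl aq
Reagents that add atoms: none
Why: In this copper hydride catalysed asymmetric conjugate reduction (1,4-hydroboration) of a 4-substituted coumarin, the ligated Cu–H delivers hydride to one face of C4 and sets 4S under ligand control, while the boron ketene acetal formed by exchange with the borane protects the lactone from over-reduction until work-up.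

Step 4
Reactants: 6 (4S)-5,7-bis(tert-butyldimethylsilyloxy)-4-propylchroman-2-one
Product: 7 (4S)-5,7-dihydroxy-4-propylchroman-2-one
Conditions: Bu4NF, AcOH, THF, 0 °C
Reagents that add atoms: none
Why: Fluoride cleaves the aryl silyl ethers with acetic acid as buffer so that no free phenoxide attacks the lactone, and a shift of the lactone to the other ortho oxygen would regenerate the same compound and leave C4 untouched.

Step 5
Reactants: 7 (4S)-5,7-dihydroxy-4-propylchroman-2-one; 8 acetyl chloride
Product: 11 methyl (3S)-3-(3-acetyl-2,4,6-trihydroxyphenyl)hexanoate, via 8-acetyl lactone 9 (not isolated), via 6-acetyl lactone 10 (not isolated)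
Conditions: AcCl (1.1 equiv), AlCl3, CH2Cl2–PhNO2, 0 °C to rt; ice/HCl; crude in HCl (1.25 M in MeOH), 40 °C; NaHCO3 before concentration
Reagents that add atoms: acetyl chloride, CC(=O)Cl; methanol, CO
Why: Friedel–Crafts acylation of an alkylphloroglucinol nucleus (the first acetyl group deactivates the ring towards a second) is followed by acid-catalysed lactone methanolysis, and because C6 and C8 of the lactone become equivalent once the ring is open, both acetyl lactones converge on one ester and the site of acylation does not matter.

Step 6
Reactants: 11 methyl (3S)-3-(3-acetyl-2,4,6-trihydroxyphenyl)hexanoate; 12 1-bromo-3-methylbut-2-ene (prenyl bromide)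
Product: 13 methyl (3S)-3-[3-acetyl-2,4,6-trihydroxy-5-(3-methylbut-2-enyl)phenyl]hexanoate
Conditions: NaOMe (1.1 equiv), MeOH, 0 °C; prenyl bromide (1.0 equiv), 0 °C to rt; AcOH quench
Reagents that add atoms: 1-bromo-3-methylbut-2-ene, CC(C)=CCBr
Why: This is the classical nuclear prenylation of an acylphloroglucinol anion, in which the protic solvent favours C- over O-alkylation, only attack at the single remaining ring CH can rearomatise, and methoxide in methanol leaves the methyl ester unchanged and reopens any lactone.

Step 7
Reactants: 13 methyl (3S)-3-[3-acetyl-2,4,6-trihydroxy-5-(3-methylbut-2-enyl)phenyl]hexanoate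
Product: 14 methyl (3S)-3-[3-acetyl-2-hydroxy-4,6-bis(methoxymethoxy)-5-(3-methylbut-2-enyl)phenyl]hexanoate
Conditions: MOMCl (2.1 equiv), i-Pr2NEt, CH2Cl2, −10 °C
Reagents that add atoms: chloromethyl methyl ether, COCCl
Why: Partial acetalisation of a 2,4,6-trihydroxyacetophenone regularly stops with one chelated hydroxyl left, and here the hydroxyl between the acetyl group and the branched benzylic carbon is the most shielded and keeps the hydrogen bond, so only the oxygen that is to become O1 should stay free.

Step 8
Reactants: 14 methyl (3S)-3-[3-acetyl-2-hydroxy-4,6-bis(methoxymethoxy)-5-(3-methylbut-2-enyl)phenyl]hexanoate; 15 N,N-dimethylformamide dimethyl acetal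
Product: 17 methyl (3S)-3-[5,7-bis(methoxymethoxy)-6-(3-methylbut-2-enyl)-4-oxo-4H-chromen-8-yl]hexanoate, via enaminone 16 (not isolated)
Conditions: DMF-DMA, toluene, 90 °C; evaporate; AcOH, 60 °C
Reagents that add atoms: N,N-dimethylformamide dimethyl acetal, COC(OC)N(C)C
Why: Condensation of the methyl ketone with the formamide acetal and acid-induced addition–elimination by the neighbouring phenol is the standard enaminone route to 2,3-unsubstituted chromones, the O1–C2 bond can form from the one free hydroxyl only, and acetic acid buffered by the released amine is mild enough for the MOM ethers and the prenyl group.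

Step 9
Reactants: 17 methyl (3S)-3-[5,7-bis(methoxymethoxy)-6-(3-methylbut-2-enyl)-4-oxo-4H-chromen-8-yl]hexanoate; 18 methylmagnesium bromide; 19 iodomethane
Product: 21 methyl (3S)-3-[(2S,3S)-5,7-bis(methoxymethoxy)-2,3-dimethyl-6-(3-methylbut-2-enyl)-4-oxochroman-8-yl]hexanoate, via magnesium enolate 20 (not isolated)
Conditions: CuBr·SMe2 (5 mol %), 1-[2-(dicyclohexylphosphino)ferrocenyl]ethyldiphenylphosphine (Rev-Josiphos, 6 mol %, antipode giving the 2S product), MeMgBr (1.3 equiv), t-BuOMe, −78 °C; then MeI (10 equiv), DMPU, −78 to −30 °C; NH4Cl aq at −30 °C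
Reagents that add atoms: methylmagnesium bromide, C[Mg]Br; iodomethane, CI
Why: The methylcopper species formed from CuBr·SMe2, the diphosphine and MeMgBr binds the C2=C3 bond as a π-complex, adds at C2 to give a trivalent copper intermediate and eliminates reductively to make C2–CH3, which interrupts the cyclic conjugation of the pyranone and leaves the C3=C4 magnesium enolate 20; MeI then alkylates C3 once DMPU has loosened the Mg–O aggregate. The closest known reactions are the copper/ferrocenyl diphosphine catalysed conjugate addition of alkyl Grignard reagents to 2,3-unsubstituted chromones and the alkylative trapping of the magnesium enolates that such additions give with cyclic enones (three-component coupling), with methyl as the transferred group and trapping in the same flask being the least explored variants. No ring is closed. C2 (S) is set by the ligand, which decides the face of the flat chromone that copper approaches, the side-chain centre on C8 being too remote to override it; C3 (S) is set by C2, because MeI attacks the half-chair enolate anti to the pseudoaxial C2 methyl group, and since the trans (diequatorial) ketone is also the thermodynamic isomer, brief contact with Et3N after work-up would correct any cis material. The step needs 1,4- over 1,2-addition, attack on the chromone rather than on the methyl ester, C- over O-methylation and an enolate that keeps its C2–O1 bond: the unsubstituted C2=C3 bond makes this the most reactive type of chromone, the C4 carbonyl oxygen and the 5-OMOM oxygen can bind magnesium together and polarise the acceptor, the ester is shielded by its β-branch and the two ortho substituents and is inert at −78 °C, and staying at or below −30 °C suppresses expulsion of the C8a phenoxide.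

Step 10
Reactants: 21 methyl (3S)-3-[(2S,3S)-5,7-bis(methoxymethoxy)-2,3-dimethyl-6-(3-methylbut-2-enyl)-4-oxochroman-8-yl]hexanoate
Product: 22 methyl (3S)-3-[(2S,3S)-5,7-dihydroxy-2,3-dimethyl-6-(3-methylbut-2-enyl)-4-oxochroman-8-yl]hexanoate (CNP0068017.3)
Conditions: HCl (1.25 M in MeOH), 40 °C; NaHCO3 before concentration
Reagents that add atoms: none
Why: Acid-catalysed acetal exchange of aryl MOM ethers with methanol is widely used on prenylated phloroglucinol ketones; here methanol as solvent keeps the side chain as the open methyl ester instead of a lactone with the C7 hydroxyl, the trans C2/C3 arrangement is the stable one under acid, and neutralisation before evaporation guards against lactonisation and against cyclisation of the prenyl group onto a phenol.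

**Compound list**
1 | phloroglucinol | Oc1cc(O)cc(O)c1 | starting material
2 | ethyl 3-oxohexanoate | CCCC(=O)CC(=O)OCC | starting material
3 | 5,7-dihydroxy-4-propyl-2H-chromen-2-one | CCCC1=CC(=O)Oc2cc(O)cc(O)c12 | intermediate
4 | 5,7-bis(tert-butyldimethylsilyloxy)-4-propyl-2H-chromen-2-one | CCCC1=CC(=O)Oc2cc(O[Si](C)(C)C(C)(C)C)cc(O[Si](C)(C)C(C)(C)C)c12 | intermediate
5 | (4S)-5,7-bis(tert-butyldimethylsilyloxy)-4-propyl-2-(4,4,5,5-tetramethyl-1,3,2-dioxaborolan-2-yloxy)-4H-chromene (boron ketene acetal, not isolated) | CCC[C@H]1C=C(OB2OC(C)(C)C(C)(C)O2)Oc3cc(O[Si](C)(C)C(C)(C)C)cc(O[Si](C)(C)C(C)(C)C)c13 | intermediate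
6 | (4S)-5,7-bis(tert-butyldimethylsilyloxy)-4-propylchroman-2-one | CCC[C@H]1CC(=O)Oc2cc(O[Si](C)(C)C(C)(C)C)cc(O[Si](C)(C)C(C)(C)C)c21 | intermediate
7 | (4S)-5,7-dihydroxy-4-propylchroman-2-one | CCC[C@H]1CC(=O)Oc2cc(O)cc(O)c21 | intermediate
8 | acetyl chloride | CC(=O)Cl | starting material
9 | (4S)-8-acetyl-5,7-dihydroxy-4-propylchroman-2-one (not isolated) | CCC[C@H]1CC(=O)Oc2c(C(C)=O)c(O)cc(O)c21 | intermediate
10 | (4S)-6-acetyl-5,7-dihydroxy-4-propylchroman-2-one (not isolated) | CCC[C@H]1CC(=O)Oc2cc(O)c(C(C)=O)c(O)c21 | intermediate
11 | methyl (3S)-3-(3-acetyl-2,4,6-trihydroxyphenyl)hexanoate | CCC[C@@H](CC(=O)OC)c1c(O)cc(O)c(C(C)=O)c1O | intermediate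
12 | 1-bromo-3-methylbut-2-ene | CC(C)=CCBr | starting material
13 | methyl (3S)-3-[3-acetyl-2,4,6-trihydroxy-5-(3-methylbut-2-enyl)phenyl]hexanoate | CCC[C@@H](CC(=O)OC)c1c(O)c(CC=C(C)C)c(O)c(C(C)=O)c1O | intermediate
14 | methyl (3S)-3-[3-acetyl-2-hydroxy-4,6-bis(methoxymethoxy)-5-(3-methylbut-2-enyl)phenyl]hexanoate | CCC[C@@H](CC(=O)OC)c1c(OCOC)c(CC=C(C)C)c(OCOC)c(C(C)=O)c1O | intermediate
15 | N,N-dimethylformamide dimethyl acetal | COC(OC)N(C)C | starting material
16 | methyl (3S)-3-{3-[(E)-3-(dimethylamino)prop-2-enoyl]-2-hydroxy-4,6-bis(methoxymethoxy)-5-(3-methylbut-2-enyl)phenyl}hexanoate (not isolated) | CCC[C@@H](CC(=O)OC)c1c(OCOC)c(CC=C(C)C)c(OCOC)c(C(=O)/C=C/N(C)C)c1O | intermediate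
17 | methyl (3S)-3-[5,7-bis(methoxymethoxy)-6-(3-methylbut-2-enyl)-4-oxo-4H-chromen-8-yl]hexanoate | CCC[C@@H](CC(=O)OC)c1c(OCOC)c(CC=C(C)C)c(OCOC)c2c1OC=CC2=O | intermediate
18 | methylmagnesium bromide | C[Mg]Br | starting material
19 | iodomethane | CI | starting material
20 | bromomagnesium (2S)-8-[(3S)-1-methoxy-1-oxohexan-3-yl]-5,7-bis(methoxymethoxy)-2-methyl-6-(3-methylbut-2-enyl)-2H-chromen-4-olate (not isolated) | CCC[C@@H](CC(=O)OC)c1c(OCOC)c(CC=C(C)C)c(OCOC)c2c1O[C@@H](C)C=C2O[Mg]Br | intermediate
21 | methyl (3S)-3-[(2S,3S)-5,7-bis(methoxymethoxy)-2,3-dimethyl-6-(3-methylbut-2-enyl)-4-oxochroman-8-yl]hexanoate | CCC[C@@H](CC(=O)OC)c1c(OCOC)c(CC=C(C)C)c(OCOC)c2c1O[C@@H](C)[C@H](C)C2=O | intermediate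
22 | methyl (3S)-3-[(2S,3S)-5,7-dihydroxy-2,3-dimethyl-6-(3-methylbut-2-enyl)-4-oxochroman-8-yl]hexanoate | CCC[C@@H](CC(=O)OC)c1c(O)c(CC=C(C)C)c(O)c2c1O[C@@H](C)[C@H](C)C2=O | target

Total step count: 10. Longest linear sequence: 10 steps (1 to 22).

**Steps most likely to fail**

Step 9.
- What may go wrong: methyl transfer to the electron-rich, 5,7-dioxygenated chromone may be slow. Once DMPU is present, the enolate may open by loss of the C8a phenoxide and reclose with erosion of the C2 configuration. Proton exchange between product and enolate may lead to a second methylation at C3.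
- Fallback: the two C–C bonds are made in separate operations with stoichiometric, established reagents. Setting out from 17, Me2CuLi with Me3SiCl in THF at −78 °C is used; this chlorosilane-accelerated cuprate addition is long used on chromones and leaves esters alone. It should give the silyl enol ether F1 as a pair of C2 epimers, a form in which the enolate cannot open.
- Aqueous citric acid then frees the (2S)-2-methylchromanone F2 and its (2R) epimer F3. These are diastereomers because of the side-chain centre and are separated by chromatography.
- F2 is deprotonated with LiN(SiMe3)2 (1.0 equiv, THF, −78 °C; the ketone is much more acidic than the ester). It is then methylated with MeI/DMPU anti to the C2 methyl group, which rejoins the route at 21.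

Step 7.
- What may go wrong: discrimination between the two hydroxyls that flank the acetyl group may be insufficient. Acetalisation of the hydroxyl meant to become O1 would later send the ring closure to the wrong oxygen.
- Fallback: the protection is moved ahead of the prenylation, and the prenyl group is brought in by cross-coupling. Setting out from 11, MOMCl/i-Pr2NEt should give the bis-MOM acetophenone F4. The hydroxyl to be capped now lies between the acetyl group and a ring hydrogen, so it is far more open than the one next to the branched chain.
- N-Iodosuccinimide in DMF iodinates the only ring CH, which is para to the free phenol, to give the aryl iodide F5.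
- A Stille coupling of F5 with tributyl(3-methylbut-2-enyl)stannane (Pd(PPh3)4, DMF, 80 °C) comes back to the route at 14. This bypasses 13 and thereby also the anionic prenylation of step 6.

Step 3.
- What may go wrong: hydride delivery to C4 may be slow or poorly face-selective, because C4 is fully substituted and crowded by the peri 5-silyloxy group.
- Fallback: the C4–propyl bond is formed at the stereocentre instead of the C4–H bond. Setting out from 1, ethyl propiolate with ZnCl2 at 100 °C should give 5,7-dihydroxycoumarin F6, and TBSCl/imidazole its bis-silyl ether F7.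
- A conjugate addition of n-PrMgBr to F7 follows, catalysed by CuBr·SMe2 and a ferrocenyl diphosphine (t-BuOMe, −78 °C, then NH4Cl aq). This is a known reaction of 4-unsubstituted coumarins, and it returns to the route at 6.

**Further compounds**
F1 | step 9 | methyl (3S)-3-[5,7-bis(methoxymethoxy)-2-methyl-6-(3-methylbut-2-enyl)-4-(trimethylsilyloxy)-2H-chromen-8-yl]hexanoate, both C2 epimers | CCC[C@@H](CC(=O)OC)c1c(OCOC)c(CC=C(C)C)c(OCOC)c2c1OC(C)C=C2O[Si](C)(C)C
F2 | step 9 | methyl (3S)-3-[(2S)-5,7-bis(methoxymethoxy)-2-methyl-6-(3-methylbut-2-enyl)-4-oxochroman-8-yl]hexanoate | CCC[C@@H](CC(=O)OC)c1c(OCOC)c(CC=C(C)C)c(OCOC)c2c1O[C@@H](C)CC2=O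
F3 | step 9 | methyl (3S)-3-[(2R)-5,7-bis(methoxymethoxy)-2-methyl-6-(3-methylbut-2-enyl)-4-oxochroman-8-yl]hexanoate | CCC[C@@H](CC(=O)OC)c1c(OCOC)c(CC=C(C)C)c(OCOC)c2c1O[C@H](C)CC2=O
F4 | step 7 | methyl (3S)-3-[3-acetyl-2-hydroxy-4,6-bis(methoxymethoxy)phenyl]hexanoate | CCC[C@@H](CC(=O)OC)c1c(OCOC)cc(OCOC)c(C(C)=O)c1O
F5 | step 7 | methyl (3S)-3-[3-acetyl-2-hydroxy-5-iodo-4,6-bis(methoxymethoxy)phenyl]hexanoate | CCC[C@@H](CC(=O)OC)c1c(OCOC)c(I)c(OCOC)c(C(C)=O)c1O
F6 | step 3 | 5,7-dihydroxy-2H-chromen-2-one | O=C1C=Cc2c(O)cc(O)cc2O1
F7 | step 3 | 5,7-bis(tert-butyldimethylsilyloxy)-2H-chromen-2-one | O=C1C=Cc2c(O[Si](C)(C)C(C)(C)C)cc(O[Si](C)(C)C(C)(C)C)cc2O1
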